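## Structural features

- The target 18 is the 3-hydroxy-4-methoxybenzoate of a trans-fused bicyclo[5.4.0]undecene diol. Ring A is a cyclohexene (C1–C6, trisubstituted C5=C6, methyl on C6), ring B is a cycloheptane (C3, C4, C7–C11), and the two rings share the C3–C4 bond.
- There are four stereocentres, all R. C3, C4 and C11 are contiguous: H3 and H4 are anti, and C11 is a fully substituted methyl carbinol directly on the ring fusion. C1, which carries the ester oxygen, is separated from C3 by the C2 methylene.
- The C1–O bond is cis to H3, so it is pseudoaxial on ring A and trans to the C3–C11 bond.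
- C7 is a quaternary gem-dimethyl carbon bonded to the fusion carbon C4, so every bond made at C4 or C8 is formed next to a neopentyl centre.
- The fragile groups are the tertiary alcohol at C11 (loss of water under acid), the secondary allylic benzoate at C1 (ionisation, allylic transposition, hydrogenolysis), the free phenol (competes in acylations) and the aryl ester link (strong nucleophiles).
- The real difficulty is the C3/C4/C11 triad beside a seven-membered ring flanked by two fully substituted carbons, and the delivery of oxygen to the pseudoaxial position at C1.
- The key step exploits C8–C9–C10, the only unsubstituted stretch of ring B. A C8=C9 alkene can be made there by joining a vinyl group on C7 to an allyl group on C11 and then saturated, with C3, C4 and C11 already fixed on ring A.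

## Logic of the disconnections

**18 ⇒ 17.** The phenolic O–H is masked as a silyl ether. The phenol would otherwise compete as a nucleophile when the benzoic acid is activated. The forward step must remove an aryl silyl ether without touching the allylic benzoate or the tertiary alcohol, which buffered fluoride does.

**17 ⇒ 13 + 16.** The acyl C–O bond of the C1 ester is cut. This separates the aromatic part from the terpenoid diol. The forward acylation must pick the secondary allylic alcohol over the tertiary one, which sterics ensure.

**16 ⇒ 14.** The O–Si bond is cut. One operation silylates both acidic sites of 14 and then frees the carboxylic acid again.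

**13 ⇒ 12.** The C1–O bond is cut, going back to an allylic C–H bond. This removes one stereocentre and all oxidation-state handling on ring A from the earlier steps. The forward step must oxidise the ring methylene at the more substituted alkene terminus and deliver oxygen to the face cis to H3.

**12 ⇒ 11.** A C8=C9 double bond is added retrosynthetically. The forward step must saturate a cis-disubstituted alkene and leave the trisubstituted C5=C6 alkene alone.

**11 ⇒ 10.** The C8=C9 bond is cut (key disconnection). Ring B disappears and a monocyclic cyclohexene remains, carrying a vinyl group on C7 and an allyl group on C11. All three stereocentres of 11 sit on or next to ring A and pass unchanged into 10. The structures of 10 and 11 were checked atom by atom against 18: C3, C4 and C11 have the same sense (R) in all three, so nothing needed correcting, and the tertiary alcohol is best left unprotected. The forward step needs the two terminal alkenes to react in preference to C5=C6 and to find each other intramolecularly.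

**10 ⇒ 8 + 9.** The C10–C11 bond is cut. The carbinol becomes a methyl ketone and the allyl group a commercial Grignard reagent. The forward addition must take place on the ketone face anti to C4. The order chosen (allyl onto the methyl ketone, not methyl onto an allyl ketone) is the one for which the Felkin–Anh model predicts 11R.

**8 ⇒ 7.** C3 is epimerised retrosynthetically. The kinetic Diels–Alder adduct of an E-diene is the cis isomer, so the trans relationship must come from equilibration of the ketone α-carbon. The forward step needs only a clear thermodynamic preference for trans.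

**7 ⇒ 5 + 6.** The C1–C2 and C3–C4 bonds are cut (Diels–Alder). Ring A and the C4 stereocentre fall away to an acyclic triene and a four-carbon enone. The forward step needs regiocontrol, which the 1-alkyl and 3-methyl groups of the diene both supply in the same sense. It also needs endo selectivity and control of absolute configuration by a chiral Lewis acid.

**5 ⇒ 4 ⇒ 2 (through 3) ⇒ 1.** The two C=C bonds of the diene are cut one after the other, and the aldehyde is traced to the acid. A single Wittig reaction with an allylic ylide would give E/Z mixtures, and only the E-diene can react. The diene is therefore built in two olefinations: a stabilised ylide fixes the E geometry, and a methylenation adds the terminal CH2. The aldehyde 3 is volatile and is not isolated.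

## Other disconnections considered

**Alternative 1:** vinyl radical closure of ring A.
- Cut: the C4–C5 bond (and the C3–H bond), going from the bicyclic C11 ketone with a C1 silyl ether, A1, back to a 2-substituted 4,4-dimethylcycloheptenone with a vinyl iodide side chain, A2.
- Forward key step: a tin hydride or silane radical chain generates the C5 vinyl radical from A2. It would add to the enone β-carbon C4 in a 6-endo-trig closure, and hydrogen transfer to the α-keto radical would set C3.
- In favour: ring A and both fusion centres form in one step. The C1 oxygen enters at the right oxidation level and configuration from a small chiral building block. This is better than the chosen plan, which has to oxidise C1 late.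
- Against: the radical must bond to C4 next to the quaternary C7, so simple reduction of the vinyl radical would compete. The face of attack at C4 would be steered only by the distant C1 silyl ether. The hydrogen transfer to C3 is kinetic and need not give the trans fusion. C3 stays α to a ketone and could be equilibrated, so on this point the two plans are equal (compare step 5).
- Against, at C11: the carbinol would have to be made by methyl addition to a flexible cycloheptanone, where no clear facial bias can be named. The chosen plan sets C11 on an open-chain ketone before ring B exists.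
- Step economy: about four steps after A1 against five after 11, so equal there. The assembly of A2 in enantiopure form would cost more than the six steps that lead to 10.

**Alternative 2:** enzymatic cyclisation.
- Cut: the C4–C7, C3–C4 and C11–O bonds together, going from the 1-deoxy alcohol A3 (identical with 12) back to farnesyl diphosphate A4.
- Forward key step: a class 1 sesquiterpene synthase would ionise A4, form C4–C7 by 1,11-closure, then C3–C4 by 1,6-closure after a hydride shift, and let water capture the C11 cation.
- In favour: one step would build both rings and three stereocentres without protecting groups. On step and atom economy it is clearly better than the chosen plan.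
- Equal: the finish from A3 would be steps 9 to 12 of the chosen route, so the C1 oxidation, the least secure chemical step, is shared.
- Against: the plan rests on an enzyme with exactly this product profile (trans fusion, this absolute configuration, water capture in place of proton loss). Such an enzyme would have to be found or engineered, and cyclases of this family tend to give several olefins and alcohols from one cation. A failure could not be repaired by changing reagents, whereas each stereocentre of the chosen plan is tied to a nameable control element.

**Alternative 3:** cation–diene closure with carboxylate capture.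
- Cut: the C4–C7 and C1–O bonds, going from the doubly acylated target A5 back to a ring A cyclohexadiene carrying a tertiary chloride and a C11 trifluoroacetate, A6, and silver 3-acetoxy-4-methoxybenzoate A7.
- Forward key step: monovalent silver of A7 would abstract chloride from C7. The cation would attack the diene terminus C4 and close ring B, and the carboxylate would trap the allyl cation at C1.
- In favour: ring B and the ester would be made in one operation, with no allylic oxidation and no separate acylation. On convergence and on the number of steps after the key step it is better than the chosen plan.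
- Against: a tertiary cation can lose a proton or be trapped directly by the carboxylate faster than it closes a seven-membered ring. Nothing in A6 enforces the trans fusion at C4, the 1,4-cis delivery of the carboxylate, or capture at C1 over C5. The tertiary trifluoroacetate at C11 could itself ionise in the presence of silver. A6 is a sensitive 1,3-cyclohexadiene that would have to be made enantiopure with the C11 centre in place. Two acyl protecting groups would have to be removed beside the C1 benzoate, against one silyl ether in the chosen plan.
- Comparison: the chosen plan is longer but spreads the four stereochemical decisions over four steps, each with its own control.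

Key step: step 7

Remarks on the chemistry:
- Atom locants C1–C11 are those of the target and are used for every intermediate.
- Assumption: the sense of induction in step 4 is taken from the binding model of the protonated oxazaborolidine (B–O coordination syn to the vinyl group plus an α-C–H···O contact). This model assigns attack on the Cα re face of the enone to the catalyst built from (R)-α,α-diphenylprolinol. This assignment was derived from the model, not from a remembered result, and both antipodes of the catalyst are available.

## Route

Step 1
Reactants: 1 2,2-dimethylbut-3-enoic acid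
Product: 2 2,2-dimethylbut-3-en-1-ol
Conditions: LiAlH4, Et2O, 0 °C → rt; aq. NaOH work-up
Reagents that add atoms: none
Why: Hydride reduction of a carboxylic acid to the primary alcohol; the isolated vinyl group is inert to LiAlH4 and the quaternary α-carbon excludes side reactions, and the volatile alcohol is handled as an ether solution.

Step 2
Reactants: 2 2,2-dimethylbut-3-en-1-ol
Product: 4 (E)-5,5-dimethylhepta-3,6-dien-2-one, via 2,2-dimethylbut-3-enal 3 (not isolated)
Conditions: (COCl)2, DMSO, Et3N, CH2Cl2, −78 °C → rt; then Ph3P=CHC(O)CH3, 40 °C
Reagents that add atoms: 1-(triphenylphosphoranylidene)propan-2-one, CC(=O)C=P(c1ccccc1)(c1ccccc1)c1ccccc1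
Why: Swern oxidation followed in the same flask by a Wittig reaction, so that the volatile, non-enolisable aldehyde 3 is never isolated; a carbonyl-stabilised ylide gives the E-enone reliably, the more so with an α-quaternary aldehyde.

Step 3
Reactants: 4 (E)-5,5-dimethylhepta-3,6-dien-2-one
Product: 5 (E)-2,5,5-trimethylhepta-1,3,6-triene
Conditions: Ph3PCH3Br, KOtBu, THF, 0 °C → rt
Reagents that add atoms: methyltriphenylphosphonium bromide, C[P+](c1ccccc1)(c1ccccc1)c1ccccc1.[Br-]
Why: Wittig methylenation; the non-stabilised ylide attacks the carbonyl carbon and not the enone β-carbon, and the E geometry of the existing alkene is untouched, so the diene is a single isomer that can reach the s-cis conformation.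

Step 4
Reactants: 5 (E)-2,5,5-trimethylhepta-1,3,6-triene; 6 methyl vinyl ketone (but-3-en-2-one)
Product: 7 1-[(1S,2R)-4-methyl-2-(2-methylbut-3-en-2-yl)cyclohex-3-en-1-yl]ethan-1-one (cis: acetyl on C3 and the tertiary alkyl group on C4 on the same face)
Conditions: (R)-B-(o-tolyl)oxazaborolidine from (R)-α,α-diphenylprolinol (20 mol %), Tf2NH, CH2Cl2, −78 → −40 °C
Reagents that add atoms: none
Why: Enantioselective Lewis acid catalysed Diels–Alder reaction of an enone; the 1-alkyl and 3-methyl groups of the diene both direct the acetyl-bearing carbon to C3 (the early C1–C2 bond forms at the unhindered diene CH2), and the endo transition state of the E-diene places acetyl and the C4 substituent cis. The chiral oxazaborolidinium ion shields one enone face with a phenyl group so that the diene adds to the Cα re face, which fixes C4 as R (C3 is formed S and is corrected in step 5).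

Step 5
Reactants: 7 1-[(1S,2R)-4-methyl-2-(2-methylbut-3-en-2-yl)cyclohex-3-en-1-yl]ethan-1-one
Product: 8 1-[(1R,2R)-4-methyl-2-(2-methylbut-3-en-2-yl)cyclohex-3-en-1-yl]ethan-1-one (trans)
Conditions: NaOMe (cat.), MeOH, rt
Reagents that add atoms: none
Why: Base-mediated epimerisation of the ketone α-carbon through the enolate; the trans isomer, which can place both large groups equatorial or both anti, is the thermodynamic one, and C4 carries no acidic hydrogen and keeps its configuration, so C3 becomes R relative to it.

Step 6
Reactants: 8 1-[(1R,2R)-4-methyl-2-(2-methylbut-3-en-2-yl)cyclohex-3-en-1-yl]ethan-1-one; 9 allylmagnesium bromide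
Product: 10 (2R)-2-[(1R,2R)-4-methyl-2-(2-methylbut-3-en-2-yl)cyclohex-3-en-1-yl]pent-4-en-2-ol
Conditions: Et2O, −78 °C; then aq. NH4Cl
Reagents that add atoms: none
Why: Grignard 1,2-addition to a ketone under Felkin–Anh control; C4 with its tertiary alkyl group is the large α-substituent and stands perpendicular to the carbonyl plane, the carbonyl oxygen lies near C2 and the methyl near H3, and the allyl group enters anti to C4 past H3, which gives 11R. The low temperature and the high nucleophilicity of the allyl reagent keep enolisation of the hindered ketone down.

Step 7
Reactants: 10 (2R)-2-[(1R,2R)-4-methyl-2-(2-methylbut-3-en-2-yl)cyclohex-3-en-1-yl]pent-4-en-2-ol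
Product: 11 (4aR,9R,9aR)-3,5,5,9-tetramethyl-2,4a,5,8,9,9a-hexahydro-1H-benzo[7]annulen-9-ol (trans-fused; alkenes C5=C6 and C8=C9)
Conditions: second-generation Grubbs catalyst RuCl2(=CHPh)(PCy3)(H2IMes) (5 mol %), CH2Cl2 (2 mM), 40 °C
Reagents that add atoms: none
Why: Ring-closing olefin metathesis through metallacyclobutanes: the ruthenium benzylidene exchanges onto the unhindered terminal alkene of the allyl group, the new alkylidene at C9 adds across the vinyl group on C7 in an intramolecular [2+2] cycloaddition, and cycloreversion releases the C8=C9 alkene and a ruthenium methylidene that carries the chain, while ethylene escapes and makes the closure irreversible. The closest known reaction type is the closure of 1,8-dienes to cycloheptenes with this catalyst, including substrates with an allylic quaternary carbon and a free tertiary homoallylic alcohol. Ring B is closed as a seven-membered ring in which both alkene carbons end up inside the ring, and the ring size allows only the Z alkene. No stereocentre is formed, and C3, C4 and C11 are untouched because no bond to them is made or broken. The step needs chemoselectivity for the two monosubstituted alkenes over the trisubstituted C5=C6 alkene, which the low metathesis reactivity of trisubstituted ring alkenes provides. It also needs ring closure to beat oligomerisation, which is secured by high dilution, by the trans placement of the two side chains on adjacent ring A carbons and by the gem-dimethyl group on C7 that favours the folded conformer. Because the catalyst loads on the allyl terminus, the hindered neopentyl-type vinyl group is only asked to take part in the fast intramolecular step.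

Step 8
Reactants: 11 (4aR,9R,9aR)-3,5,5,9-tetramethyl-2,4a,5,8,9,9a-hexahydro-1H-benzo[7]annulen-9-ol
Product: 12 (4aR,9R,9aR)-3,5,5,9-tetramethyl-2,4a,5,6,7,8,9,9a-octahydro-1H-benzo[7]annulen-9-ol
Conditions: H2 (1 atm), RhCl(PPh3)3 (5 mol %), toluene–EtOH, rt
Reagents that add atoms: none
Why: Homogeneous hydrogenation with RhCl(PPh3)3 discriminates strongly by alkene substitution, so the cis-disubstituted C8=C9 bond is reduced and the trisubstituted C5=C6 bond stays; no stereocentre is formed and nothing in the molecule is prone to hydrogenolysis at this stage.

Step 9
Reactants: 12 (4aR,9R,9aR)-3,5,5,9-tetramethyl-2,4a,5,6,7,8,9,9a-octahydro-1H-benzo[7]annulen-9-ol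
Product: 13 (2R,4aR,9R,9aR)-3,5,5,9-tetramethyl-2,4a,5,6,7,8,9,9a-octahydro-1H-benzo[7]annulene-2,9-diol (C1 hydroxyl cis to H3)
Conditions: SeO2 (cat.), t-BuOOH, CH2Cl2, 0 °C → rt
Reagents that add atoms: tert-butyl hydroperoxide, CC(C)(C)OO (terminal oxidant; its oxygen reaches C1 by way of selenium dioxide, O=[Se]=O)
Why: Allylic hydroxylation by SeO2 (ene reaction at C5 with removal of an allylic hydrogen, then [2,3]-sigmatropic shift of the allylseleninic acid); selenium dioxide oxidises the ring methylene at the more substituted alkene terminus, here C1, in preference to the C6 methyl and the tertiary C4–H. The ene step removes the pseudoaxial H1, which is the one aligned with the π system and cis to H3, and the suprafacial shift returns oxygen to that same face, so the pseudoaxial 1R alcohol is expected; the tertiary alcohol is inert under these near-neutral conditions.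

Step 10
Reactants: 14 isovanillic acid (3-hydroxy-4-methoxybenzoic acid)
Product: 16 3-[(tert-butyldimethylsilyl)oxy]-4-methoxybenzoic acid, via tert-butyldimethylsilyl 3-[(tert-butyldimethylsilyl)oxy]-4-methoxybenzoate 15 (not isolated)
Conditions: TBSCl (2.5 equiv), imidazole, DMF, rt; then AcOH–THF–H2O, rt
Reagents that add atoms: tert-butyldimethylsilyl chloride, CC(C)(C)[Si](C)(C)Cl
Why: Silylation of both acidic sites followed by selective hydrolysis of the silyl ester, which is far more labile than the aryl silyl ether; the phenol is thereby masked against self-acylation in step 11.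

Step 11
Reactants: 13 (2R,4aR,9R,9aR)-3,5,5,9-tetramethyl-2,4a,5,6,7,8,9,9a-octahydro-1H-benzo[7]annulene-2,9-diol; 16 3-[(tert-butyldimethylsilyl)oxy]-4-methoxybenzoic acid
Product: 17 (2R,4aR,9R,9aR)-9-hydroxy-3,5,5,9-tetramethyl-2,4a,5,6,7,8,9,9a-octahydro-1H-benzo[7]annulen-2-yl 3-[(tert-butyldimethylsilyl)oxy]-4-methoxybenzoate
Conditions: DCC, DMAP (cat.), CH2Cl2, 0 °C → rt
Reagents that add atoms: none
Why: Steglich esterification; the acylpyridinium intermediate acylates the secondary allylic alcohol with retention at C1 (the C1–O bond is not broken), while the tertiary C11 alcohol is too hindered to react, and the basic, non-ionising conditions avoid allylic transposition.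

Step 12
Reactants: 17 (2R,4aR,9R,9aR)-9-hydroxy-3,5,5,9-tetramethyl-2,4a,5,6,7,8,9,9a-octahydro-1H-benzo[7]annulen-2-yl 3-[(tert-butyldimethylsilyl)oxy]-4-methoxybenzoate
Product: 18 (2R,4aR,9R,9aR)-9-hydroxy-3,5,5,9-tetramethyl-2,4a,5,6,7,8,9,9a-octahydro-1H-benzo[7]annulen-2-yl 3-hydroxy-4-methoxybenzoate (target)
Conditions: Bu4NF, AcOH, THF, 0 °C
Reagents that add atoms: none
Why: Fluoride cleavage of an aryl silyl ether, which is fast at 0 °C; buffering with acetic acid keeps the medium close to neutral so that the allylic benzoate is neither cleaved nor ionised and the tertiary alcohol is not dehydrated.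

## Compound list

1 | 2,2-dimethylbut-3-enoic acid | C=CC(C)(C)C(=O)O | starting material
2 | 2,2-dimethylbut-3-en-1-ol | C=CC(C)(C)CO | intermediate
3 | 2,2-dimethylbut-3-enal | C=CC(C)(C)C=O | intermediate (not isolated)
4 | (E)-5,5-dimethylhepta-3,6-dien-2-one | CC(=O)/C=C/C(C)(C)C=C | intermediate
5 | (E)-2,5,5-trimethylhepta-1,3,6-triene | CC(=C)/C=C/C(C)(C)C=C | intermediate
6 | methyl vinyl ketone | CC(=O)C=C | starting material
7 | 1-[(1S,2R)-4-methyl-2-(2-methylbut-3-en-2-yl)cyclohex-3-en-1-yl]ethan-1-one (cis) | C1C[C@H](C(C)=O)[C@@H](C=C1C)C(C)(C)C=C | intermediate
8 | 1-[(1R,2R)-4-methyl-2-(2-methylbut-3-en-2-yl)cyclohex-3-en-1-yl]ethan-1-one (trans) | C1C[C@@H](C(C)=O)[C@@H](C=C1C)C(C)(C)C=C | intermediate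
9 | allylmagnesium bromide | C=CC[Mg]Br | starting material
10 | (2R)-2-[(1R,2R)-4-methyl-2-(2-methylbut-3-en-2-yl)cyclohex-3-en-1-yl]pent-4-en-2-ol | C1C[C@@H]([C@](C)(O)CC=C)[C@@H](C=C1C)C(C)(C)C=C | intermediate
11 | (4aR,9R,9aR)-3,5,5,9-tetramethyl-2,4a,5,8,9,9a-hexahydro-1H-benzo[7]annulen-9-ol | C1C[C@@H]2[C@@H](C=C1C)C(C)(C)C=CC[C@@]2(C)O | intermediate
12 | (4aR,9R,9aR)-3,5,5,9-tetramethyl-2,4a,5,6,7,8,9,9a-octahydro-1H-benzo[7]annulen-9-ol | C1C[C@@H]2[C@@H](C=C1C)C(C)(C)CCC[C@@]2(C)O | intermediate
13 | (2R,4aR,9R,9aR)-3,5,5,9-tetramethyl-2,4a,5,6,7,8,9,9a-octahydro-1H-benzo[7]annulene-2,9-diol | O[C@@H]1C[C@@H]2[C@@H](C=C1C)C(C)(C)CCC[C@@]2(C)O | intermediate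
14 | isovanillic acid (3-hydroxy-4-methoxybenzoic acid) | COc1ccc(C(=O)O)cc1O | starting material
15 | tert-butyldimethylsilyl 3-[(tert-butyldimethylsilyl)oxy]-4-methoxybenzoate | COc1ccc(C(=O)O[Si](C)(C)C(C)(C)C)cc1O[Si](C)(C)C(C)(C)C | intermediate (not isolated)
16 | 3-[(tert-butyldimethylsilyl)oxy]-4-methoxybenzoic acid | COc1ccc(C(=O)O)cc1O[Si](C)(C)C(C)(C)C | intermediate
17 | (2R,4aR,9R,9aR)-9-hydroxy-3,5,5,9-tetramethyl-2,4a,5,6,7,8,9,9a-octahydro-1H-benzo[7]annulen-2-yl 3-[(tert-butyldimethylsilyl)oxy]-4-methoxybenzoate | COc1ccc(C(=O)O[C@@H]2C[C@@H]3[C@@H](C=C2C)C(C)(C)CCC[C@@]3(C)O)cc1O[Si](C)(C)C(C)(C)C | intermediate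
18 | (2R,4aR,9R,9aR)-9-hydroxy-3,5,5,9-tetramethyl-2,4a,5,6,7,8,9,9a-octahydro-1H-benzo[7]annulen-2-yl 3-hydroxy-4-methoxybenzoate | COc1ccc(C(=O)O[C@@H]2C[C@@H]3[C@@H](C=C2C)C(C)(C)CCC[C@@]3(C)O)cc1O | target

## Step count and least certain steps

Total step count: 12. Longest linear sequence: 11 steps (steps 1–9, 11 and 12); step 10 is a one-step side branch.

**Step 7 (key step).** The process most likely to go wrong is slow engagement of the neopentyl-type vinyl group. The alkylidene formed at the allyl terminus would then be diverted into intermolecular metathesis. Alternatively, after catalyst decay to a ruthenium hydride, the allyl double bond could migrate and a ring one carbon smaller would close.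

The fallback moves the ring B alkene one bond away from the quaternary carbon. It sets out again from 6 and comes back at 12.
- Commercial 2,2-dimethylpent-4-enal F1 is taken through the two olefinations of steps 2 and 3 to the enone (E)-5,5-dimethylocta-3,7-dien-2-one F2 and the triene (E)-2,5,5-trimethylocta-1,3,7-triene F3.
- Diels–Alder reaction of F3 with 6 under the conditions of step 4 should give the cis ketone 1-[(1S,2R)-4-methyl-2-(2-methylpent-4-en-2-yl)cyclohex-3-en-1-yl]ethan-1-one F4, which NaOMe in MeOH equilibrates to the trans ketone 1-[(1R,2R)-4-methyl-2-(2-methylpent-4-en-2-yl)cyclohex-3-en-1-yl]ethan-1-one F5.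
- Vinylmagnesium bromide, adding in the same Felkin–Anh sense as in step 6, gives the vinyl carbinol (2R)-2-[(1R,2R)-4-methyl-2-(2-methylpent-4-en-2-yl)cyclohex-3-en-1-yl]but-3-en-2-ol F6.
- Ring-closing metathesis with the same ruthenium catalyst then joins an unhindered allyl group on C7 to the vinyl carbinol and forms C9=C10 in the bicyclic diene alcohol (4aR,9R,9aR)-3,5,5,9-tetramethyl-2,4a,5,6,9,9a-hexahydro-1H-benzo[7]annulen-9-ol F7.
- Hydrogenation as in step 8 converts F7 into 12.

**Step 4.** The likely failures are insufficient facial discrimination and acid-induced oligomerisation of the electron-rich triene. The diene terminus that bonds to the enone α-carbon carries a tertiary alkyl group, and a strong Brønsted acid is present.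

The fallback replaces catalyst control by a covalently bound auxiliary. It sets out from 5 and comes back at 7.
- Triene 5 is combined with the commercial dienophile (R)-3-acryloyl-4-benzyl-1,3-oxazolidin-2-one F8 and Et2AlCl in CH2Cl2 at −78 °C. The chelated s-cis imide is shielded on one face by the benzyl group, and the adduct (4R)-4-benzyl-3-[(1S,2R)-4-methyl-2-(2-methylbut-3-en-2-yl)cyclohex-3-ene-1-carbonyl]-1,3-oxazolidin-2-one F9 is expected.
- Transamination with MeNH(OMe)·HCl and AlMe3 gives the amide (1S,2R)-N-methoxy-N,4-dimethyl-2-(2-methylbut-3-en-2-yl)cyclohex-3-ene-1-carboxamide F10 and returns the auxiliary.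
- MeMgBr in THF converts F10 into 7. Any epimerisation at C3 on the way is harmless because step 5 follows.

**Step 6.** The likely failure is poor facial selectivity. Allylmagnesium reagents react through early, cyclic transition states and discriminate little. Enolisation of the hindered ketone would add to the loss.

The fallback builds the carbinol in two bond-forming events. It sets out from 8 and comes back at 10.
- Corey–Chaykovsky epoxidation of 8 with dimethylsulfonium methylide (Me3SI, n-BuLi, THF, −10 °C) is a more sterically demanding and irreversible addition. It should deliver the CH2 group anti to C4 and give the epoxide (2S)-2-methyl-2-[(1R,2R)-4-methyl-2-(2-methylbut-3-en-2-yl)cyclohex-3-en-1-yl]oxirane F11. The diastereomers can be separated at this stage.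
- Copper-catalysed opening of F11 at its CH2 terminus with vinylmagnesium bromide (CuI cat., THF, −30 °C) gives 10.

**Step 9.** The likely failures are delivery of oxygen to the wrong face (if approach to C5 on the face of the pseudoaxial H1 is hindered by the C7 methyl groups), over-oxidation to the enone, and some oxidation of the C6 methyl group.

The fallback sets C1 by reduction and inversion. It sets out from crude 13 (mixed with its C1 epimer and enone) and comes back at 17.
- MnO2 in CH2Cl2 converts the whole mixture into the enone (4aR,9R,9aR)-9-hydroxy-3,5,5,9-tetramethyl-1,4a,5,6,7,8,9,9a-octahydro-2H-benzo[7]annulen-2-one F12.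
- Luche reduction (NaBH4, CeCl3·7H2O, MeOH, −78 °C) by axial hydride delivery should give the pseudoequatorial alcohol (2S,4aR,9R,9aR)-3,5,5,9-tetramethyl-2,4a,5,6,7,8,9,9a-octahydro-1H-benzo[7]annulene-2,9-diol F13.
- Mitsunobu esterification of F13 with 16 (PPh3, DIAD, THF, 0 °C) inverts C1 and gives 17 directly, in place of step 11.

## Further compounds

F1 | step 7 | 2,2-dimethylpent-4-enal (purchased) | C=CCC(C)(C)C=O
F2 | step 7 | (E)-5,5-dimethylocta-3,7-dien-2-one | CC(=O)/C=C/C(C)(C)CC=C
F3 | step 7 | (E)-2,5,5-trimethylocta-1,3,7-triene | CC(=C)/C=C/C(C)(C)CC=C
F4 | step 7 | 1-[(1S,2R)-4-methyl-2-(2-methylpent-4-en-2-yl)cyclohex-3-en-1-yl]ethan-1-one | C1C[C@H](C(C)=O)[C@@H](C=C1C)C(C)(C)CC=C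
F5 | step 7 | 1-[(1R,2R)-4-methyl-2-(2-methylpent-4-en-2-yl)cyclohex-3-en-1-yl]ethan-1-one | C1C[C@@H](C(C)=O)[C@@H](C=C1C)C(C)(C)CC=C
F6 | step 7 | (2R)-2-[(1R,2R)-4-methyl-2-(2-methylpent-4-en-2-yl)cyclohex-3-en-1-yl]but-3-en-2-ol | C1C[C@@H]([C@](C)(O)C=C)[C@@H](C=C1C)C(C)(C)CC=C
F7 | step 7 | (4aR,9R,9aR)-3,5,5,9-tetramethyl-2,4a,5,6,9,9a-hexahydro-1H-benzo[7]annulen-9-ol | C1C[C@@H]2[C@@H](C=C1C)C(C)(C)CC=C[C@@]2(C)O
F8 | step 4 | (R)-3-acryloyl-4-benzyl-1,3-oxazolidin-2-one (purchased) | C=CC(=O)N1[C@H](Cc2ccccc2)COC1=O
F9 | step 4 | (4R)-4-benzyl-3-[(1S,2R)-4-methyl-2-(2-methylbut-3-en-2-yl)cyclohex-3-ene-1-carbonyl]-1,3-oxazolidin-2-one | C1C[C@H](C(=O)N2[C@H](Cc3ccccc3)COC2=O)[C@@H](C=C1C)C(C)(C)C=C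
F10 | step 4 | (1S,2R)-N-methoxy-N,4-dimethyl-2-(2-methylbut-3-en-2-yl)cyclohex-3-ene-1-carboxamide | C1C[C@H](C(=O)N(C)OC)[C@@H](C=C1C)C(C)(C)C=C
F11 | step 6 | (2S)-2-methyl-2-[(1R,2R)-4-methyl-2-(2-methylbut-3-en-2-yl)cyclohex-3-en-1-yl]oxirane | C1C[C@@H]([C@@]2(C)CO2)[C@@H](C=C1C)C(C)(C)C=C
F12 | step 9 | (4aR,9R,9aR)-9-hydroxy-3,5,5,9-tetramethyl-1,4a,5,6,7,8,9,9a-octahydro-2H-benzo[7]annulen-2-one | O=C1C[C@@H]2[C@@H](C=C1C)C(C)(C)CCC[C@@]2(C)O
F13 | step 9 | (2S,4aR,9R,9aR)-3,5,5,9-tetramethyl-2,4a,5,6,7,8,9,9a-octahydro-1H-benzo[7]annulene-2,9-diol | O[C@H]1C[C@@H]2[C@@H](C=C1C)C(C)(C)CCC[C@@]2(C)O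
A1 | alternative 1 | trans-fused bicyclic C11 ketone with C1 tert-butyldimethylsilyl ether | CC(C)(C)[Si](C)(C)O[C@@H]1C[C@@H]2[C@@H](C=C1C)C(C)(C)CCCC2=O
A2 | alternative 1 | 2-[(2R,3E)-2-[(tert-butyldimethylsilyl)oxy]-4-iodo-3-methylbut-3-en-1-yl]-4,4-dimethylcyclohept-2-en-1-one | CC(C)(C)[Si](C)(C)O[C@H](CC1=CC(C)(C)CCCC1=O)/C(C)=C/I
A3 | alternative 2 | 1-deoxy core alcohol (identical with 12) | C1C[C@@H]2[C@@H](C=C1C)C(C)(C)CCC[C@@]2(C)O
A4 | alternative 2 | (2E,6E)-farnesyl diphosphate | CC(C)=CCC/C(C)=C/CC/C(C)=C/COP(=O)(O)OP(=O)(O)O
A5 | alternative 3 | target carrying an aryl acetate and a C11 trifluoroacetate | COc1ccc(C(=O)O[C@@H]2C[C@@H]3[C@@H](C=C2C)C(C)(C)CCC[C@@]3(C)OC(=O)C(F)(F)F)cc1OC(C)=O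
A6 | alternative 3 | ring A 1,3-diene with C7 tertiary chloride and C11 trifluoroacetate | CC1=CC[C@H](C=C1)[C@@](C)(CCCC(C)(C)Cl)OC(=O)C(F)(F)F
A7 | alternative 3 | silver 3-acetoxy-4-methoxybenzoate | COc1ccc(C(=O)[O-])cc1OC(C)=O.[Ag+]
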